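The ten-membered ring of the target, with its C1(10) and C4(5) alkenes (the former epoxidised last) and oxygen at C3, is a eudesmane decalin whose C5–C10 ring-fusion bond is cut. Irradiation of the ring-A 3-silyloxy-1,3-diene of a cis-fused 13-nor-eudesman-6α,12-olide opens that bond in one conrotatory 6π step and gives the cyclodeca-1(10),2,4-triene directly. The precursor is the 5α-H,10α-methyl (not 5β,10β) diastereomer: only there does the diequatorial trans-lactone at C6/C7 fix ring B so that C6 is pseudoaxial and C9 pseudoequatorial on the diene ring, the helicity that opens to 1(10)E,4Z.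

Key step: step 17

Remark on numbering: bicyclic and ten-membered compounds carry eudesmane/germacrane numbering (C11–C12 = lactone carbons, C14 = methyl on C10, C15 = methyl on C4); β is the face of the C7–C11 bond, α the face of the C6–O bond.
Remark on the ring fusion: in the 5β-H,10β-methyl isomer the same lactone would hold C9 pseudoaxial and C6 pseudoequatorial on ring A, and the opening would lead to the 1(10)Z,4E triene; the route therefore uses the 5α,10α series.
Assumption: LiAl[(R)-1,1′-bi-2-naphtholate]2 is taken to select the same enantioface of enone 6 as of cyclohex-2-enone; compounds 1, 5, 7, 10, 11 and 32 are commercial.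

Step 1
Reactants: 1 angelic acid
Product: 2 (Z)-2-methylbut-2-en-1-ol
Conditions: LiAlH4, Et2O, 0 °C
Reagents that add atoms: none
Why: Hydride reduction of an α,β-unsaturated acid to the allylic alcohol should leave the trisubstituted Z alkene untouched at low temperature.

Step 2
Reactants: 2 (Z)-2-methylbut-2-en-1-ol
Product: 3 [(2S,3R)-2,3-dimethyloxiran-2-yl]methanol
Conditions: Ti(OiPr)4 (10 mol %), L-(+)-diethyl tartrate (12 mol %), tBuOOH, 4 Å MS, CH2Cl2, −20 °C
Reagents that add atoms: tert-butyl hydroperoxide, CC(C)(C)OO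
Why: Sharpless asymmetric epoxidation, in which the titanium L-(+)-tartrate complex delivers oxygen to the face of the allylic alcohol that makes C2 S and C3 R.

Step 3
Reactants: 3 [(2S,3R)-2,3-dimethyloxiran-2-yl]methanol
Product: 4 (2R,3R)-2,3-dimethyloxirane-2-carboxylic acid
Conditions: RuCl3 (2 mol %), NaIO4, CCl4/MeCN/H2O, rt
Reagents that add atoms: water, O
Why: Ruthenium tetroxide oxidation (Sharpless conditions) takes the primary alcohol through the aldehyde hydrate to the acid without opening the epoxide; both centres are retained and only the CIP descriptor at C2 changes.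

Step 4
Reactants: 5 1,4-dioxaspiro[4.5]dec-6-en-8-one
Product: 6 9-methyl-1,4-dioxaspiro[4.5]dec-6-en-8-one (racemic)
Conditions: LiN(iPr)2, THF, −78 °C; MeI
Reagents that add atoms: iodomethane, CI
Why: Kinetic α′-enolate alkylation (the γ-carbon is the ketal carbon and has no hydrogen); the new centre is racemic and is re-set in step 7.

Step 5
Reactants: 6 9-methyl-1,4-dioxaspiro[4.5]dec-6-en-8-one; 7 dimethyl malonate
Product: 8 dimethyl 2-[(6R)-9-methyl-8-oxo-1,4-dioxaspiro[4.5]decan-6-yl]propanedioate (both C9 epimers)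
Conditions: LiAl[(R)-1,1′-bi-2-naphtholate]2 (10 mol %), KOtBu (9 mol %), 4 Å MS, THF, rt
Reagents that add atoms: none
Why: Catalytic asymmetric Michael addition of a malonate to a cyclic enone with the heterobimetallic aluminium lithium binaphtholate; the catalyst should select the enantioface of C6 (6R), and the epimeric methyl centre at C9 is of no consequence.

Step 6
Reactants: 8 dimethyl 2-[(6R)-9-methyl-8-oxo-1,4-dioxaspiro[4.5]decan-6-yl]propanedioate
Product: 9 methyl 2-[(6R)-9-methyl-8-oxo-1,4-dioxaspiro[4.5]decan-6-yl]acetate (both C9 epimers)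
Conditions: LiCl, H2O, DMSO, 140 °C
Reagents that add atoms: none
Why: Krapcho dealkoxycarbonylation (chloride demethylates one ester, the carboxylate loses CO2) under neutral conditions that spare the ketal and do not touch C6.

Step 7
Reactants: 9 methyl 2-[(6R)-9-methyl-8-oxo-1,4-dioxaspiro[4.5]decan-6-yl]acetate; 10 (S)-1-phenylethylamine; 11 ethyl vinyl ketone
Product: 14 methyl 2-[(6R,9S)-9-methyl-8-oxo-9-(3-oxopentyl)-1,4-dioxaspiro[4.5]decan-6-yl]acetate, via phenylethyl imine 12 (not isolated), via Michael-adduct imine 13 (not isolated)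
Conditions: 10, 4 Å MS, toluene, 40 °C; 11, THF, 40 °C; 10% aq. AcOH, rt
Reagents that add atoms: water, O
Why: Deracemising Michael addition of a chiral imine (d'Angelo), in which the secondary enamine reacts at the more substituted α-carbon and the (S)-phenylethyl group shields one face, so that the 3-oxopentyl chain should enter cis to the C6 side chain and the quaternary centre becomes 9S (the later 10α-methyl).

Step 8
Reactants: 14 methyl 2-[(6R,9S)-9-methyl-8-oxo-9-(3-oxopentyl)-1,4-dioxaspiro[4.5]decan-6-yl]acetate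
Product: 15 methyl 8,8-ethylenedioxy-3-oxo-13-nor-10-epi-eudesm-4-en-12-oate (7R,10S; 7β-CH2CO2Me, 10α-CH3)
Conditions: NaOMe, MeOH, 0 → 60 °C
Reagents that add atoms: none
Why: Intramolecular aldol condensation (second half of a Robinson annulation) of the ethyl ketone methylene onto the ring ketone gives the tetrasubstituted enone without touching a stereocentre.

Step 9
Reactants: 15 methyl 8,8-ethylenedioxy-3-oxo-13-nor-10-epi-eudesm-4-en-12-oate
Product: 16 methyl 8,8-ethylenedioxy-3-(triethylsilyloxy)-13-nor-10-epi-eudesma-3,5-dien-12-oate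
Conditions: Et3SiOTf, Et3N, CH2Cl2, 0 °C
Reagents that add atoms: triethylsilyl trifluoromethanesulfonate, CC[Si](CC)(CC)OS(=O)(=O)C(F)(F)F
Why: Soft enolisation of the enone with a silyl triflate and an amine gives the thermodynamically favoured extended dienol ether by loss of a C6 hydrogen.

Step 10
Reactants: 16 methyl 8,8-ethylenedioxy-3-(triethylsilyloxy)-13-nor-10-epi-eudesma-3,5-dien-12-oate
Product: 17 methyl 8,8-ethylenedioxy-6α-hydroxy-3-oxo-13-nor-10-epi-eudesm-4-en-12-oate
Conditions: mCPBA, NaHCO3, CH2Cl2, −20 °C; aq. citric acid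
Reagents that add atoms: 3-chloroperbenzoic acid, OOC(=O)c1cccc(Cl)c1
Why: Vinylogous Rubottom oxidation at the γ-terminus C6; attack should be axial on the face of the angular methyl (as with 3,5-dienol derivatives of 4-en-3-ones) and anti to the pseudoaxial C7 side chain, which gives 6α-OH.

Step 11
Reactants: 17 methyl 8,8-ethylenedioxy-6α-hydroxy-3-oxo-13-nor-10-epi-eudesm-4-en-12-oate
Product: 19 8,8-ethylenedioxy-3-oxo-4αH,5αH-13-nor-10-epi-eudesman-6α,12-olide, via cis-fused hydroxy ester 18 (not isolated)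
Conditions: [Ir(cod)(PCy3)(py)]PF6 (5 mol %), H2 (1–4 bar), CH2Cl2, rt; then camphorsulfonic acid (cat.), rt
Reagents that add atoms: none
Why: Hydroxyl-directed homogeneous hydrogenation, in which the allylic 6α-hydroxyl binds the cationic iridium centre and hydrogen is delivered to C4=C5 on the same face (5α-H cis to the 10α-methyl, 4α-H); in the cis-decalin the 6α-hydroxyl and the 7β side chain become diequatorial and acid should close the trans-lactone.

Step 12
Reactants: 19 8,8-ethylenedioxy-3-oxo-4αH,5αH-13-nor-10-epi-eudesman-6α,12-olide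
Product: 21 8,8-ethylenedioxy-3-oxo-4αH,5αH-13-nor-10-epi-eudesm-1-en-6α,12-olide, via trimethylsilyl enol ether 20 (not isolated)
Conditions: LiN(iPr)2, Me3SiCl, THF, −78 °C; then Pd(OAc)2, MeCN, rt
Reagents that add atoms: none
Why: Kinetic enolisation of the ketone at the unsubstituted C2 (faster than at C4 or at the lactone) followed by Saegusa–Ito dehydrogenation of the silyl enol ether gives the 1-en-3-one.

Step 13
Reactants: 21 8,8-ethylenedioxy-3-oxo-4αH,5αH-13-nor-10-epi-eudesm-1-en-6α,12-olide
Product: 22 3,8-dioxo-4αH,5αH-13-nor-10-epi-eudesm-1-en-6α,12-olide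
Conditions: PPTS, acetone/H2O, 55 °C
Reagents that add atoms: water, O
Why: Acid-catalysed hydrolysis of the dioxolane under mild conditions that the enone and the γ-lactone tolerate.

Step 14
Reactants: 22 3,8-dioxo-4αH,5αH-13-nor-10-epi-eudesm-1-en-6α,12-olide
Product: 23 3ξ,8β-dihydroxy-4αH,5αH-13-nor-10-epi-eudesm-1-en-6α,12-olide
Conditions: NaBH4, CeCl3·7H2O, MeOH, −78 °C
Reagents that add atoms: none
Why: Luche reduction of both carbonyl groups; at C8 the axial approach is blocked by C1, which is 1,3-diaxial on ring B in the lactone-locked chair, so hydride should enter from the α face and give the axial 8β-alcohol (the usual result for cyclohexanones with a syn-axial carbon), while the C3 configuration is irrelevant.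

Step 15
Reactants: 23 3ξ,8β-dihydroxy-4αH,5αH-13-nor-10-epi-eudesm-1-en-6α,12-olide
Product: 24 8β-hydroxy-3-oxo-4αH,5αH-13-nor-10-epi-eudesm-1-en-6α,12-olide
Conditions: MnO2, CH2Cl2, rt
Reagents that add atoms: none
Why: Manganese dioxide oxidises only the allylic C3 alcohol back to the enone and leaves the saturated, hindered 8β-alcohol.

Step 16
Reactants: 24 8β-hydroxy-3-oxo-4αH,5αH-13-nor-10-epi-eudesm-1-en-6α,12-olide
Product: 25 3,8β-bis(tert-butyldimethylsilyloxy)-5αH-13-nor-10-epi-eudesma-1,3-dien-6α,12-olide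
Conditions: tBuMe2SiOTf, Et3N, CH2Cl2, −78 → 0 °C
Reagents that add atoms: tert-butyldimethylsilyl trifluoromethanesulfonate, CC(C)(C)[Si](C)(C)OS(=O)(=O)C(F)(F)F
Why: One reagent silylates the 8β-alcohol and effects soft enolisation of the enone towards C4, its only enolisable α-position because C10 is quaternary, to give the 3-silyloxy-1,3-diene.

Step 17
Reactants: 25 3,8β-bis(tert-butyldimethylsilyloxy)-5αH-13-nor-10-epi-eudesma-1,3-dien-6α,12-olide
Product: 26 (1(10)E,2E,4Z)-3,8β-bis(tert-butyldimethylsilyloxy)-13-nor-germacra-1(10),2,4-trien-6α,12-olide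
Conditions: hν (300 nm), degassed pentane/Et2O, −78 °C, to about half conversion; 25 recovered and re-irradiated
Reagents that add atoms: none
Why: Excitation of the homoannular diene C1=C2–C3(OSi)=C4 triggers a conrotatory 6π electrocyclic ring opening that cleaves the C5–C10 σ bond, so rings A and B merge into the ten-membered ring by ring expansion and not by an end-to-end closure. The closest known reaction type is the provitamin D to previtamin D opening and the opening of fused hexalin dienes to cyclodecatrienes. No stereocentre is created: C6, C7 and C8 are untouched and C5 and C10 become trigonal. The step needs torquoselectivity, with C9 turning outward and C6 inward, to give 1(10)E,4Z. Ring opening follows the ground-state twist of the diene, pseudoaxial groups at the sp3 termini turning inward, and in 25 the diequatorial trans-lactone freezes ring B in the chair in which C6 and the C10 methyl are pseudoaxial and C9 and H5 pseudoequatorial on ring A. Low temperature and partial conversion limit photochemical re-closure and the thermal 1,7-hydrogen shift of the triene.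

Step 18
Reactants: 26 (1(10)E,2E,4Z)-3,8β-bis(tert-butyldimethylsilyloxy)-13-nor-germacra-1(10),2,4-trien-6α,12-olide
Product: 27 (1(10)E,4Z)-8β-(tert-butyldimethylsilyloxy)-3-oxo-13-nor-germacra-1(10),4-dien-6α,12-olide
Conditions: Bu4NF, AcOH, THF, −78 °C (crude 26 used cold)
Reagents that add atoms: none
Why: Fluoride cleaves the silyl enol ether far faster than the secondary alkyl silyl ether, and kinetic α-protonation of the dienolate at C2 should give the 3-ketone conjugated with C4=C5 while C1=C10 stays in place.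

Step 19
Reactants: 27 (1(10)E,4Z)-8β-(tert-butyldimethylsilyloxy)-3-oxo-13-nor-germacra-1(10),4-dien-6α,12-olide
Product: 28 (3S,1(10)E,4Z)-8β-(tert-butyldimethylsilyloxy)-3-hydroxy-13-nor-germacra-1(10),4-dien-6α,12-olide
Conditions: (R)-2-methyl-CBS-oxazaborolidine, catecholborane, toluene, −78 °C
Reagents that add atoms: none
Why: Corey–Bakshi–Shibata reduction of an α-methyl enone, in which the catalyst tells the alkenyl side (large) from the CH2 side (small) and the (R)-catalyst should deliver hydride to the face that gives the 3S alcohol.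

Step 20
Reactants: 28 (3S,1(10)E,4Z)-8β-(tert-butyldimethylsilyloxy)-3-hydroxy-13-nor-germacra-1(10),4-dien-6α,12-olide
Product: 31 (3S,1(10)E,4Z)-8β-(tert-butyldimethylsilyloxy)-3-hydroxygermacra-1(10),4,11(13)-trien-6α,12-olide, via Mannich base 29 (not isolated), via ammonium iodide 30 (not isolated)
Conditions: LiN(iPr)2 (2.4 equiv), THF, −78 °C; Me2N=CH2 I, −78 → 0 °C; MeI, MeOH, rt; aq. NaHCO3
Reagents that add atoms: N,N-dimethylmethyleneiminium iodide, C=[N+](C)C.[I-]
Why: α-Methylenation of the lactone by Mannich reaction of its enolate with Eschenmoser's salt (the C3 alkoxide is a spectator), quaternisation and elimination of trimethylamine; C11 becomes trigonal.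

Step 21
Reactants: 31 (3S,1(10)E,4Z)-8β-(tert-butyldimethylsilyloxy)-3-hydroxygermacra-1(10),4,11(13)-trien-6α,12-olide; 32 (R)-2-methylbutanoic acid
Product: 33 (3S,1(10)E,4Z)-8β-(tert-butyldimethylsilyloxy)-3-[(R)-2-methylbutanoyloxy]germacra-1(10),4,11(13)-trien-6α,12-olide
Conditions: EDC·HCl, DMAP (cat.), CH2Cl2, 0 °C
Reagents that add atoms: none
Why: Steglich-type carbodiimide esterification of the allylic alcohol at low temperature with catalytic DMAP, conditions under which the α-stereocentre of the acid should not epimerise.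

Step 22
Reactants: 33 (3S,1(10)E,4Z)-8β-(tert-butyldimethylsilyloxy)-3-[(R)-2-methylbutanoyloxy]germacra-1(10),4,11(13)-trien-6α,12-olide
Product: 34 (3S,1(10)E,4Z)-8β-hydroxy-3-[(R)-2-methylbutanoyloxy]germacra-1(10),4,11(13)-trien-6α,12-olide
Conditions: HF·pyridine, pyridine, THF, 0 °C → rt
Reagents that add atoms: none
Why: Buffered fluoride desilylation without base, which the α-methylene lactone and the ester should survive.

Step 23
Reactants: 34 (3S,1(10)E,4Z)-8β-hydroxy-3-[(R)-2-methylbutanoyloxy]germacra-1(10),4,11(13)-trien-6α,12-olide; 4 (2R,3R)-2,3-dimethyloxirane-2-carboxylic acid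
Product: 35 (3S,1(10)E,4Z)-8β-[(2R,3R)-2,3-dimethyloxirane-2-carbonyloxy]-3-[(R)-2-methylbutanoyloxy]germacra-1(10),4,11(13)-trien-6α,12-olide
Conditions: 2,4,6-Cl3C6H2COCl, Et3N, THF; then DMAP, toluene, rt
Reagents that add atoms: none
Why: Yamaguchi esterification through the mixed anhydride acylates the hindered 8β-alcohol; the acid has no α-hydrogen and its epoxide is not touched.

Step 24
Reactants: 35 (3S,1(10)E,4Z)-8β-[(2R,3R)-2,3-dimethyloxirane-2-carbonyloxy]-3-[(R)-2-methylbutanoyloxy]germacra-1(10),4,11(13)-trien-6α,12-olide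
Product: 36 CNP0265335.1 (1R,10R-epoxide)
Conditions: mCPBA, NaHCO3, CH2Cl2, 0 °C
Reagents that add atoms: 3-chloroperbenzoic acid, OOC(=O)c1cccc(Cl)c1
Why: Prilezhaev epoxidation of the only electron-rich alkene, C1=C10 (C4=C5 carries two allylic acyloxy groups, C11=C13 is conjugated); syn addition to the E alkene from its exposed outer face should give the trans 1R,10R epoxide.

Compound list
1 | angelic acid, (Z)-2-methylbut-2-enoic acid | C/C=C(/C)C(=O)O | starting material
2 | (Z)-2-methylbut-2-en-1-ol | C/C=C(/C)CO | intermediate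
3 | [(2S,3R)-2,3-dimethyloxiran-2-yl]methanol | OC[C@]1(C)O[C@@H]1C | intermediate
4 | (2R,3R)-2,3-dimethyloxirane-2-carboxylic acid | OC(=O)[C@]1(C)O[C@@H]1C | intermediate
5 | 1,4-dioxaspiro[4.5]dec-6-en-8-one | O=C1C=CC2(CC1)OCCO2 | starting material
6 | 9-methyl-1,4-dioxaspiro[4.5]dec-6-en-8-one (racemic) | O=C1C=CC2(CC1C)OCCO2 | intermediate
7 | dimethyl malonate | COC(=O)CC(=O)OC | starting material
8 | dimethyl 2-[(6R)-9-methyl-8-oxo-1,4-dioxaspiro[4.5]decan-6-yl]propanedioate (C9 epimers) | COC(=O)C(C(=O)OC)[C@H]1CC(=O)C(C)CC12OCCO2 | intermediate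
9 | methyl 2-[(6R)-9-methyl-8-oxo-1,4-dioxaspiro[4.5]decan-6-yl]acetate (C9 epimers) | COC(=O)C[C@H]1CC(=O)C(C)CC12OCCO2 | intermediate
10 | (S)-1-phenylethylamine | C[C@H](N)c1ccccc1 | starting material
11 | ethyl vinyl ketone (pent-1-en-3-one) | CCC(=O)C=C | starting material
12 | N-[(S)-1-phenylethyl] imine of 9 | COC(=O)C[C@H]1CC(=N[C@@H](C)c2ccccc2)C(C)CC13OCCO3 | intermediate (not isolated)
13 | N-[(S)-1-phenylethyl] imine of 14 | COC(=O)C[C@H]1CC(=N[C@@H](C)c2ccccc2)[C@@](C)(CCC(=O)CC)CC13OCCO3 | intermediate (not isolated)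
14 | methyl 2-[(6R,9S)-9-methyl-8-oxo-9-(3-oxopentyl)-1,4-dioxaspiro[4.5]decan-6-yl]acetate | COC(=O)C[C@H]1CC(=O)[C@@](C)(CCC(=O)CC)CC12OCCO2 | intermediate
15 | methyl 8,8-ethylenedioxy-3-oxo-13-nor-10-epi-eudesm-4-en-12-oate (7β side chain, 10α-methyl) | C[C@@]12CCC(=O)C(C)=C1C[C@H](CC(=O)OC)C3(C2)OCCO3 | intermediate
16 | 3-triethylsilyl 3,5-dienol ether of 15 | C[C@@]12CCC(O[Si](CC)(CC)CC)=C(C)C1=C[C@H](CC(=O)OC)C3(C2)OCCO3 | intermediate
17 | 6α-hydroxy enone (6α-OH, 7β side chain, 10α-methyl) | C[C@@]12CCC(=O)C(C)=C1[C@@H](O)[C@H](CC(=O)OC)C3(C2)OCCO3 | intermediate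
18 | cis-fused hydroxy ester (4α-H, 5α-H, 6α-OH, 10α-methyl) | C[C@@]12CCC(=O)[C@H](C)[C@@H]1[C@@H](O)[C@H](CC(=O)OC)C3(C2)OCCO3 | intermediate (not isolated)
19 | 8,8-ethylenedioxy-3-oxo-4αH,5αH-13-nor-10-epi-eudesman-6α,12-olide | C[C@@]12CCC(=O)[C@H](C)[C@@H]1[C@H]3OC(=O)C[C@@H]3C4(C2)OCCO4 | intermediate
20 | 3-trimethylsilyl 2-enol ether of 19 | C[C@@]12CC=C(O[Si](C)(C)C)[C@H](C)[C@@H]1[C@H]3OC(=O)C[C@@H]3C4(C2)OCCO4 | intermediate (not isolated)
21 | 8,8-ethylenedioxy-3-oxo-4αH,5αH-13-nor-10-epi-eudesm-1-en-6α,12-olide | C[C@@]12C=CC(=O)[C@H](C)[C@@H]1[C@H]3OC(=O)C[C@@H]3C4(C2)OCCO4 | intermediate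
22 | 3,8-dioxo-4αH,5αH-13-nor-10-epi-eudesm-1-en-6α,12-olide | C[C@@]12C=CC(=O)[C@H](C)[C@@H]1[C@H]3OC(=O)C[C@@H]3C(=O)C2 | intermediate
23 | 3ξ,8β-dihydroxy-4αH,5αH-13-nor-10-epi-eudesm-1-en-6α,12-olide | C[C@@]12C=CC(O)[C@H](C)[C@@H]1[C@H]3OC(=O)C[C@@H]3[C@H](O)C2 | intermediate
24 | 8β-hydroxy-3-oxo-4αH,5αH-13-nor-10-epi-eudesm-1-en-6α,12-olide | C[C@@]12C=CC(=O)[C@H](C)[C@@H]1[C@H]3OC(=O)C[C@@H]3[C@H](O)C2 | intermediate
25 | 3,8β-bis(tert-butyldimethylsilyloxy)-5αH-13-nor-10-epi-eudesma-1,3-dien-6α,12-olide | C[C@@]12C=CC(O[Si](C)(C)C(C)(C)C)=C(C)[C@@H]1[C@H]3OC(=O)C[C@@H]3[C@H](O[Si](C)(C)C(C)(C)C)C2 | intermediate (precursor of the key step)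
26 | (1(10)E,2E,4Z)-3,8β-bis(tert-butyldimethylsilyloxy)-13-nor-germacra-1(10),2,4-trien-6α,12-olide | C1C(=O)O[C@@H]2/C=C(/C)\C(O[Si](C)(C)C(C)(C)C)=C/C=C(\C)C[C@@H](O[Si](C)(C)C(C)(C)C)[C@@H]12 | intermediate (product of the key step)
27 | (1(10)E,4Z)-8β-(tert-butyldimethylsilyloxy)-3-oxo-13-nor-germacra-1(10),4-dien-6α,12-olide | C1C(=O)O[C@@H]2/C=C(/C)C(=O)C/C=C(\C)C[C@@H](O[Si](C)(C)C(C)(C)C)[C@@H]12 | intermediate
28 | (3S)-3-hydroxy analogue of 27 | C1C(=O)O[C@@H]2/C=C(/C)[C@@H](O)C/C=C(\C)C[C@@H](O[Si](C)(C)C(C)(C)C)[C@@H]12 | intermediate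
29 | 11-(dimethylaminomethyl) derivative of 28 (C11 epimers) | CN(C)CC1C(=O)O[C@@H]2/C=C(/C)[C@@H](O)C/C=C(\C)C[C@@H](O[Si](C)(C)C(C)(C)C)[C@@H]12 | intermediate (not isolated)
30 | trimethylammonium iodide of 29 | C[N+](C)(C)CC1C(=O)O[C@@H]2/C=C(/C)[C@@H](O)C/C=C(\C)C[C@@H](O[Si](C)(C)C(C)(C)C)[C@@H]12.[I-] | intermediate (not isolated)
31 | (3S,1(10)E,4Z)-8β-(tert-butyldimethylsilyloxy)-3-hydroxygermacra-1(10),4,11(13)-trien-6α,12-olide | C=C1C(=O)O[C@@H]2/C=C(/C)[C@@H](O)C/C=C(\C)C[C@@H](O[Si](C)(C)C(C)(C)C)[C@@H]12 | intermediate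
32 | (R)-2-methylbutanoic acid | CC[C@@H](C)C(=O)O | starting material
33 | 3-O-[(R)-2-methylbutanoyl] derivative of 31 | C=C1C(=O)O[C@@H]2/C=C(/C)[C@@H](OC(=O)[C@H](C)CC)C/C=C(\C)C[C@@H](O[Si](C)(C)C(C)(C)C)[C@@H]12 | intermediate
34 | 8β-hydroxy compound from 33 | C=C1C(=O)O[C@@H]2/C=C(/C)[C@@H](OC(=O)[C@H](C)CC)C/C=C(\C)C[C@@H](O)[C@@H]12 | intermediate
35 | 8-O-[(2R,3R)-2,3-dimethyloxirane-2-carbonyl] derivative of 34 | C=C1C(=O)O[C@@H]2/C=C(/C)[C@@H](OC(=O)[C@H](C)CC)C/C=C(\C)C[C@@H](OC(=O)[C@]3(C)O[C@@H]3C)[C@@H]12 | intermediate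
36 | CNP0265335.1 | C=C1C(=O)O[C@@H]2/C=C(/C)[C@@H](OC(=O)[C@H](C)CC)C[C@H]3O[C@]3(C)C[C@@H](OC(=O)[C@]3(C)O[C@@H]3C)[C@@H]12 | target

Total step count: 24 (21 on the main line, 3 for acid 4).
Longest linear sequence: 21 steps (steps 4–24, from 5 to 36).

Steps most likely to fail

Step 17. The process at risk is loss of torquoselectivity if the bulky axial 8β-silyloxy group, which lies 1,3-diaxial to C1, twists the locked chair, together with photochemical re-closure of the triene; in step 18 the C8 silyl ether may also be lost with the enol ether. The fallback changes what is irradiated and how C8 is protected. It sets out from 24: Me3SiOTf and Et3N give the bis(trimethylsilyl) diene F1, in which both silyl groups are small; irradiation as in step 17 gives the bis(trimethylsilyl) triene F2; buffered Bu4NF at −78 °C removes both silyl groups and gives the hydroxy dienone F3; tBuMe2SiCl and imidazole in DMF silylate the 8β-hydroxyl, and the route is rejoined at 27.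

Step 5. The process at risk is slow addition at the β-carbon next to the quaternary ketal carbon and poor enantioface selection. The fallback replaces asymmetric catalysis by resolution. It sets out from 6 and 7: NaOMe (cat.) in MeOH gives the racemic malonate adduct F4; LiCl in wet DMSO gives the racemic keto ester F5; after equilibration of the methyl-bearing centre with NaOMe, preparative chromatography on a chiral stationary phase (amylose tris(3,5-dimethylphenylcarbamate)) delivers the 6R enantiomer, and the route is rejoined at 9.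

Step 11. The process at risk is lack of turnover at the tetrasubstituted enone alkene next to the quaternary C10, or hydrogen delivery to the β face through competing coordination of the ester. The fallback delivers the C5 hydrogen through a silicon tether. It sets out from 17: ClSiHMe2 and Et3N give the dimethylsilyl ether F6; Pt2[(CH2=CHSiMe2)2O]3 (cat.) in toluene effects intramolecular hydrosilylation (Tamao type), which places hydrogen on C5 on the face of O6 and silicon on C4 in the oxasilolane F7; KF and KHCO3 in MeOH cleave the α-silyl ketone and the Si–O bond to the hydroxy ester 18, which lactonises with camphorsulfonic acid, and the route is rejoined at 19.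

Further compounds
F1 | step 17 | 3,8β-bis(trimethylsilyloxy)-5αH-13-nor-10-epi-eudesma-1,3-dien-6α,12-olide | C[C@@]12C=CC(O[Si](C)(C)C)=C(C)[C@@H]1[C@H]3OC(=O)C[C@@H]3[C@H](O[Si](C)(C)C)C2
F2 | step 17 | (1(10)E,2E,4Z)-3,8β-bis(trimethylsilyloxy)-13-nor-germacra-1(10),2,4-trien-6α,12-olide | C1C(=O)O[C@@H]2/C=C(/C)\C(O[Si](C)(C)C)=C/C=C(\C)C[C@@H](O[Si](C)(C)C)[C@@H]12
F3 | step 17 | (1(10)E,4Z)-8β-hydroxy-3-oxo-13-nor-germacra-1(10),4-dien-6α,12-olide | C1C(=O)O[C@@H]2/C=C(/C)C(=O)C/C=C(\C)C[C@@H](O)[C@@H]12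
F4 | step 5 | racemic dimethyl 2-(9-methyl-8-oxo-1,4-dioxaspiro[4.5]decan-6-yl)propanedioate | COC(=O)C(C(=O)OC)C1CC(=O)C(C)CC12OCCO2
F5 | step 5 | racemic methyl 2-(9-methyl-8-oxo-1,4-dioxaspiro[4.5]decan-6-yl)acetate | COC(=O)CC1CC(=O)C(C)CC12OCCO2
F6 | step 11 | 6-O-dimethylsilyl ether of 17 | C[C@@]12CCC(=O)C(C)=C1[C@@H](O[SiH](C)C)[C@H](CC(=O)OC)C3(C2)OCCO3
F7 | step 11 | oxasilolane with Si on C4 and O6, 5α-H (product of intramolecular hydrosilylation of F6) | C[C@@]12CCC(=O)[C@]4(C)[C@@H]1[C@@H](O[Si]4(C)C)[C@H](CC(=O)OC)C3(C2)OCCO3
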